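**Plan**
- Retrosynthesis: the 7-O-MOM bond is cut last. Before it, the two aryl–CH2 bonds of ring B (C2'–CH2 and C5'–CH2) are cut together, returning each prenyl group to a 1,1-dimethylallyl ether on O3' and O4'.
- The two O–C(tertiary) bonds lead back to a 7-O-protected catechol. The isoflavone is cut at C2 (a one-carbon unit) and at the C4–C4a acyl bond, giving phloroglucinol and 3,4-dihydroxyphenylacetic acid.
- Forward: ring A (phloroglucinol) is acylated by the ring-B acid and the pyranone ring C is closed by C1 insertion; no other ring is formed. Ketal on, 7-O-MOM on, ketal off differentiates the phenols; then both tertiary ethers are installed and rearranged in one operation.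
- Enabling feature: in ring B, C2' and C5' each lie ortho to one catechol oxygen (O3' and O4'), and they are the only hydrogen-bearing ortho carbons these oxygens have, because C3' and C4' block each other.
- Stereochemistry: the target has no stereocentre and no E/Z-isomeric olefin, so nothing has to be set.

Key step: step 7

Remark: because the molecule is achiral (both olefins carry geminal methyl groups), the request for a single enantiomer is met without any stereocontrol.

**Route**

Step 1
Reactants: 1 phloroglucinol; 2 3,4-dihydroxyphenylacetic acid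
Product: 4 orobol, 3-(3,4-dihydroxyphenyl)-5,7-dihydroxychromen-4-one, via deoxybenzoin 3 (not isolated)
Conditions: BF3·OEt2 (solvent), 90 °C; then DMF, MsCl, 70 °C, one pot; aq. NaOAc work-up
Reagents that add atoms: N,N-dimethylformamide, CN(C)C=O
Why: BF3 promotes Friedel–Crafts (Houben–Hoesch-type) C-acylation of the symmetrical, highly nucleophilic phloroglucinol to give deoxybenzoin 3, whose activated methylene is formylated by the DMF/MsCl Vilsmeier-type reagent and cyclodehydrates onto the ortho hydroxyl to close the pyranone ring (the standard deoxybenzoin route to polyhydroxyisoflavones).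

Step 2
Reactants: 4 orobol
Product: 5 3-(2,2-diphenyl-1,3-benzodioxol-5-yl)-5,7-dihydroxychromen-4-one
Conditions: Ph2CCl2, Ph2O, 175 °C
Reagents that add atoms: dichlorodiphenylmethane, ClC(Cl)(c1ccccc1)c1ccccc1
Why: Thermal ketalisation with dichlorodiphenylmethane can form a five-membered ring only across the vicinal 3',4'-diol (a standard catechol protection of polyphenolic flavonoids), so the 5- and 7-hydroxyls stay free.

Step 3
Reactants: 5 3-(2,2-diphenyl-1,3-benzodioxol-5-yl)-5,7-dihydroxychromen-4-one
Product: 6 3-(2,2-diphenyl-1,3-benzodioxol-5-yl)-5-hydroxy-7-(methoxymethoxy)chromen-4-one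
Conditions: MOMCl (1.2 equiv), K2CO3, acetone, 0 °C to rt
Reagents that add atoms: chloromethyl methyl ether, COCCl
Why: Williamson-type O-alkylation takes place at the acidic, unhindered 7-OH, whereas the 5-OH is locked in a hydrogen bond to the C4 carbonyl and does not react with one equivalent of reagent under mild carbonate base.

Step 4
Reactants: 6 3-(2,2-diphenyl-1,3-benzodioxol-5-yl)-5-hydroxy-7-(methoxymethoxy)chromen-4-one
Product: 7 3-(3,4-dihydroxyphenyl)-5-hydroxy-7-(methoxymethoxy)chromen-4-one
Conditions: H2 (1 atm), 10% Pd/C, THF–MeOH, rt, stopped at full conversion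
Reagents that add atoms: none
Why: Catalytic hydrogenolysis cleaves the doubly benzylic C–O bonds of the diphenylmethylene ketal under neutral conditions that leave the acid-labile MOM acetal intact, and monitoring hydrogen uptake should stop the reaction before the chromone C2=C3 bond is reduced.

Step 5
Reactants: 7 3-(3,4-dihydroxyphenyl)-5-hydroxy-7-(methoxymethoxy)chromen-4-one; 8 3-chloro-3-methylbut-1-yne
Product: 9 5-hydroxy-7-(methoxymethoxy)-3-[3,4-bis(2-methylbut-3-yn-2-yloxy)phenyl]chromen-4-one
Conditions: 8 (3 equiv), K2CO3, KI, CuI (cat.), acetone, 55 °C, Ar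
Reagents that add atoms: none
Why: Copper-catalysed O-propargylation of phenols with a tertiary propargylic chloride (through a copper acetylide/allenylidene-type electrophile) is the standard way to aryl 1,1-dimethylpropargyl ethers and is well precedented for vicinal dihydroxyarenes, while the chelated 5-OH is too weakly nucleophilic to compete.

Step 6
Reactants: 9 5-hydroxy-7-(methoxymethoxy)-3-[3,4-bis(2-methylbut-3-yn-2-yloxy)phenyl]chromen-4-one
Product: 10 5-hydroxy-7-(methoxymethoxy)-3-[3,4-bis(2-methylbut-3-en-2-yloxy)phenyl]chromen-4-one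
Conditions: H2 (1 atm), Lindlar catalyst, quinoline, EtOAc, rt; filtration through Et3N-deactivated silica
Reagents that add atoms: none
Why: Lindlar semihydrogenation with quinoline poisoning stops both terminal alkynes at the vinyl stage and leaves the conjugated chromone olefin and the aryl ethers untouched.

Step 7
Reactants: 10 5-hydroxy-7-(methoxymethoxy)-3-[3,4-bis(2-methylbut-3-en-2-yloxy)phenyl]chromen-4-one
Product: 14 3-[3,4-dihydroxy-2,5-bis(3-methylbut-2-enyl)phenyl]-5-hydroxy-7-(methoxymethoxy)chromen-4-one, via C5' ortho-dienone 11 (not isolated), via mono-prenyl phenol 12 (not isolated), via C2' ortho-dienone 13 (not isolated)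
Conditions: PhNEt2 (degassed), 140 °C, Ar, base-washed glassware
Reagents that add atoms: none
Why: Each aryl 1,1-dimethylallyl ether undergoes a concerted suprafacial [3,3]-sigmatropic (aromatic Claisen) shift through a chair-like transition state in which the terminal vinyl carbon bonds to the ortho ring carbon, so that allyl inversion delivers the linear prenyl group, and the 2,4-cyclohexadienones 11 and 13 then tautomerise to the phenols 12 and 14 (the less hindered O4' to C5' shift is expected first, but the order does not change the outcome). The closest known reaction type is the thermal ortho-Claisen rearrangement of aryl 1,1-dimethylallyl ethers to ortho-prenylphenols, here run twice on one ring. No ring is closed and no stereocentre is created, since the sp3 carbons of the dienones are lost on enolisation. The step needs site selectivity, and the catechol supplies it: O4' can deliver only to C5' and O3' only to C2', because the other ortho carbon of each oxygen carries the neighbouring oxygen and a shift there gives a blocked dienone that can only revert. It also needs chemoselectivity against ionisation of the tertiary ethers, against Diels–Alder trapping of an ipso-dienone by its pendant vinyl group and against a further Cope shift to C6'; ring B is electron-rich, twisted and not conjugated with the carbonyl, which disfavours the trapping pathway, and the weakly basic, non-polar amine solvent suppresses ionisation and speeds enolisation of the ortho-dienones. Relief of strain between the two adjacent tertiary ethers should allow a temperature that the chromone, the chelated 5-OH and the MOM acetal tolerate.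

Step 8
Reactants: 14 3-[3,4-dihydroxy-2,5-bis(3-methylbut-2-enyl)phenyl]-5-hydroxy-7-(methoxymethoxy)chromen-4-one
Product: 15 3-[3,4-dihydroxy-2,5-bis(3-methylbut-2-enyl)phenyl]-5,7-dihydroxychromen-4-one
Conditions: conc. HCl (cat.), MeOH, 45 °C, short reaction time, Ar
Reagents that add atoms: none
Why: Acid-catalysed methanolysis of the MOM acetal runs through an oxocarbenium ion far faster than protonation of the trisubstituted prenyl olefins, so brief mild treatment should free the 7-OH without chroman formation.

**Compound list**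
1 | phloroglucinol (benzene-1,3,5-triol) | Oc1cc(O)cc(O)c1 | starting material
2 | 3,4-dihydroxyphenylacetic acid | OC(=O)Cc1ccc(O)c(O)c1 | starting material
3 | deoxybenzoin, 2-(3,4-dihydroxyphenyl)-1-(2,4,6-trihydroxyphenyl)ethanone (not isolated) | O=C(Cc1ccc(O)c(O)c1)c1c(O)cc(O)cc1O | intermediate
4 | orobol, 3-(3,4-dihydroxyphenyl)-5,7-dihydroxychromen-4-one | O=c1c(-c2ccc(O)c(O)c2)coc2cc(O)cc(O)c12 | intermediate
5 | 3-(2,2-diphenyl-1,3-benzodioxol-5-yl)-5,7-dihydroxychromen-4-one | O=c1c(-c2ccc3c(c2)OC(c2ccccc2)(c2ccccc2)O3)coc2cc(O)cc(O)c12 | intermediate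
6 | 3-(2,2-diphenyl-1,3-benzodioxol-5-yl)-5-hydroxy-7-(methoxymethoxy)chromen-4-one | COCOc1cc(O)c2c(c1)occ(-c1ccc3c(c1)OC(c1ccccc1)(c1ccccc1)O3)c2=O | intermediate
7 | 3-(3,4-dihydroxyphenyl)-5-hydroxy-7-(methoxymethoxy)chromen-4-one | COCOc1cc(O)c2c(c1)occ(-c1ccc(O)c(O)c1)c2=O | intermediate
8 | 3-chloro-3-methylbut-1-yne | CC(C)(Cl)C#C | starting material
9 | 5-hydroxy-7-(methoxymethoxy)-3-[3,4-bis(2-methylbut-3-yn-2-yloxy)phenyl]chromen-4-one | C#CC(C)(C)Oc1ccc(-c2coc3cc(OCOC)cc(O)c3c2=O)cc1OC(C)(C)C#C | intermediate
10 | 5-hydroxy-7-(methoxymethoxy)-3-[3,4-bis(2-methylbut-3-en-2-yloxy)phenyl]chromen-4-one | C=CC(C)(C)Oc1ccc(-c2coc3cc(OCOC)cc(O)c3c2=O)cc1OC(C)(C)C=C | intermediate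
11 | C5' ortho-dienone, 5-hydroxy-7-(methoxymethoxy)-3-[5-(2-methylbut-3-en-2-yloxy)-3-(3-methylbut-2-enyl)-4-oxocyclohexa-1,5-dien-1-yl]chromen-4-one (racemic, not isolated) | O=C1C(CC=C(C)C)C=C(c2coc3cc(OCOC)cc(O)c3c2=O)C=C1OC(C)(C)C=C | intermediate
12 | mono-prenyl phenol, 5-hydroxy-3-[4-hydroxy-3-(2-methylbut-3-en-2-yloxy)-5-(3-methylbut-2-enyl)phenyl]-7-(methoxymethoxy)chromen-4-one (not isolated) | CC(C)=CCc1cc(-c2coc3cc(OCOC)cc(O)c3c2=O)cc(OC(C)(C)C=C)c1O | intermediate
13 | C2' ortho-dienone, 5-hydroxy-3-[4-hydroxy-3,6-bis(3-methylbut-2-enyl)-5-oxocyclohexa-1,3-dien-1-yl]-7-(methoxymethoxy)chromen-4-one (racemic, not isolated) | O=C1C(CC=C(C)C)C(c2coc3cc(OCOC)cc(O)c3c2=O)=CC(CC=C(C)C)=C1O | intermediate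
14 | 3-[3,4-dihydroxy-2,5-bis(3-methylbut-2-enyl)phenyl]-5-hydroxy-7-(methoxymethoxy)chromen-4-one | CC(C)=CCc1cc(-c2coc3cc(OCOC)cc(O)c3c2=O)c(CC=C(C)C)c(O)c1O | intermediate
15 | 3-[3,4-dihydroxy-2,5-bis(3-methylbut-2-enyl)phenyl]-5,7-dihydroxychromen-4-one | CC(C)=CCc1cc(-c2coc3cc(O)cc(O)c3c2=O)c(CC=C(C)C)c(O)c1O | target

**Summary**
Total step count: 8 steps.
Longest linear sequence: 8 steps, from 1 and 2 to 15.

**Steps most likely to fail**

Step 7 (double Claisen). The tertiary allyl ethers may ionise and lose the C5 unit faster than they rearrange. The hindered shift to C2' may also lag, so that the allyl group goes to the oxygen-bearing ipso carbon and is trapped by intramolecular cycloaddition, or reaches C6' by a Cope shift. Fallback: setting out from 7, both catechol hydroxyls are allylated (allyl bromide, K2CO3, acetone) to 3-[3,4-bis(allyloxy)phenyl]-5-hydroxy-7-(methoxymethoxy)chromen-4-one F1. This primary ether cannot ionise or carry the gem-dimethyl tether, and should rearrange thermally (PhNEt2, 190 °C) to 3-(2,5-diallyl-3,4-dihydroxyphenyl)-5-hydroxy-7-(methoxymethoxy)chromen-4-one F2. Olefin cross-metathesis with excess 2-methylbut-2-ene (Grubbs II catalyst, CH2Cl2, 40 °C) then turns both allyl groups into prenyl groups, and the route is rejoined at 14.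

Step 5 (bis-O-propargylation). The second alkylation may stall next to the first bulky tertiary ether, the free phenol of the mono-ether may add across the neighbouring alkyne, or the 5-OH may be alkylated under forcing. Fallback: from 7, palladium-catalysed Tsuji–Trost O-allylation with tert-butyl 2-methylbut-3-en-2-yl carbonate (Pd(PPh3)4, THF, 0 °C) should give the branched bis-ether directly. It rejoins the route at 10 and makes steps 5 and 6 unnecessary; no compound outside the list lies on this path (none F0).

Step 4 (ketal hydrogenolysis). Cleavage of the diaryl ketal may be sluggish, so that saturation of the chromone C2=C3 bond competes before the catechol is fully released. Fallback: from 4 the ketal is avoided altogether. Peracetylation (Ac2O, pyridine) gives 5,7,3',4'-tetra-O-acetylorobol F3. Selective removal of the most activated 7-O-acetyl group (PhSH, imidazole, NMP, 0 °C) gives 5,3',4'-tri-O-acetylorobol F4. MOM protection (MOMCl, iPr2NEt, CH2Cl2) gives 5,3',4'-tri-O-acetyl-7-O-(methoxymethyl)orobol F5, and deacetylation (K2CO3, MeOH, 0 °C, Ar) returns to the route at 7.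

Further compounds
F1 | step 7 | 3-[3,4-bis(allyloxy)phenyl]-5-hydroxy-7-(methoxymethoxy)chromen-4-one | C=CCOc1ccc(-c2coc3cc(OCOC)cc(O)c3c2=O)cc1OCC=C
F2 | step 7 | 3-(2,5-diallyl-3,4-dihydroxyphenyl)-5-hydroxy-7-(methoxymethoxy)chromen-4-one | C=CCc1cc(-c2coc3cc(OCOC)cc(O)c3c2=O)c(CC=C)c(O)c1O
F0 | step 5 | none | none
F3 | step 4 | 5,7,3',4'-tetra-O-acetylorobol, 3-(3,4-diacetoxyphenyl)-4-oxochromene-5,7-diyl diacetate | CC(=O)Oc1cc(OC(C)=O)c2c(c1)occ(-c1ccc(OC(C)=O)c(OC(C)=O)c1)c2=O
F4 | step 4 | 5,3',4'-tri-O-acetylorobol, 3-(3,4-diacetoxyphenyl)-7-hydroxy-4-oxochromen-5-yl acetate | CC(=O)Oc1cc(O)cc2occ(-c3ccc(OC(C)=O)c(OC(C)=O)c3)c(=O)c12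
F5 | step 4 | 5,3',4'-tri-O-acetyl-7-O-(methoxymethyl)orobol, 3-(3,4-diacetoxyphenyl)-7-(methoxymethoxy)-4-oxochromen-5-yl acetate | COCOc1cc(OC(C)=O)c2c(c1)occ(-c1ccc(OC(C)=O)c(OC(C)=O)c1)c2=O
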